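**Retrosynthetic overview**

1. The plan rests on ring D: the cis-2,3-disubstituted 1,4-dioxane fused to the central arene C holds the benzylic carbon C7' (bearing catechol ring E) on O4C and C8' (bearing C9'H2OH) on O3C, a pattern that equals a (2S,3S)-trans cinnamyl epoxide inverted at C7' alone.
2. Disconnections, from the target backwards: enal C=C on ring A (Wittig); O3A–C(aryl) bond of the trans ring B (copper O-arylation of the C7 hydroxyl, retention); C7–C8 (Evans syn-aldol of the ring C aldehyde with an aryloxyacetyl imide that already holds the O4A–C8 bond); ring D (SN2 opening of the epoxide at C7' by a 2-bromophenoxide, then copper O-arylation of the C8' alkoxide).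
3. One building block, 2-bromo-4-(1,3-dioxolan-2-yl)phenol, serves twice, as ring C in the domino and as ring A in the aldol partner; the aldol is preferred to dihydroxylation of a cinnamate because it tells O7 from O8 from the outset.
4. Order of ring formation: arenes E, C and A are bought; ring D is closed in step 6 and ring B in step 13.
5. Benzyl ethers serve through both basic copper steps and are exchanged for silyl ethers once no aryl bromide or alkene is present and before the enal is made, so that the last step is a mild fluoride deprotection.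

Key step: step 6

Remark: rings are lettered A (enal arene), B (trans dioxane), C (central arene), D (cis dioxane) and E (catechol); C7–C8–C9 is the three-carbon unit of ring B (C7 on ring C), C7'–C8'–C9' that of ring D (C7' on ring E); O3 and O4 of ring A or C are the oxygens meta and para to the carbon substituent of that ring; compounds 1, 2, 7, 12, 13 and 24 are assumed to be bought.

**Route**

Step 1
Reactants: 1 3,4-bis(benzyloxy)benzaldehyde; 2 triethyl phosphonoacetate
Product: 3 ethyl (E)-3-[3,4-bis(benzyloxy)phenyl]prop-2-enoate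
Conditions: NaH, THF, 0 °C → rt
Reagents that add atoms: none
Why: Horner–Wadsworth–Emmons olefination, in which the stabilised sodium phosphonate carbanion adds to the aldehyde and collapses through the more stable anti oxaphosphetane to the E cinnamate.

Step 2
Reactants: 3 ethyl (E)-3-[3,4-bis(benzyloxy)phenyl]prop-2-enoate
Product: 4 (E)-3-[3,4-bis(benzyloxy)phenyl]prop-2-en-1-ol
Conditions: iBu2AlH (2.2 equiv), CH2Cl2, −78 °C; aq. KNaC4H4O6
Reagents that add atoms: none
Why: 1,2-reduction of the unsaturated ester by the aluminium hydride at low temperature should give the allylic alcohol and leave the alkene and the benzyl ethers alone.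

Step 3
Reactants: 4 (E)-3-[3,4-bis(benzyloxy)phenyl]prop-2-en-1-ol
Product: 5 [(2S,3S)-3-[3,4-bis(benzyloxy)phenyl]oxiran-2-yl]methanol
Conditions: Ti(OiPr)4 (10 mol%), L-(+)-diisopropyl tartrate (12 mol%), tBuOOH, 4 Å molecular sieves, CH2Cl2, −20 °C; aq. NaOH/brine work-up, Et3N-washed silica
Reagents that add atoms: tert-butyl hydroperoxide, CC(C)(C)OO
Why: Sharpless asymmetric epoxidation, in which the titanium complex of the L-(+)-tartrate delivers the peroxide oxygen to the face of the E allylic alcohol that gives the (2S,3S)-trans epoxide (C8' and, provisionally, C7'), while the catalytic sieve protocol and a basic work-up limit acid-induced opening of the electron-rich benzylic epoxide.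

Step 4
Reactants: 5 [(2S,3S)-3-[3,4-bis(benzyloxy)phenyl]oxiran-2-yl]methanol
Product: 6 (2S,3S)-2-[(benzyloxy)methyl]-3-[3,4-bis(benzyloxy)phenyl]oxirane
Conditions: NaH, BnBr, Bu4NI (cat.), THF, 0 °C → rt
Reagents that add atoms: benzyl bromide, BrCc1ccccc1
Why: Williamson etherification of the sodium alkoxide at 0 °C should outrun Payne rearrangement and leave both epoxide carbons untouched, and the resulting C9' ether later slows SN2 attack at C8' by its inductive pull.

Step 5
Reactants: 7 3-bromo-4-hydroxybenzaldehyde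
Product: 8 2-bromo-4-(1,3-dioxolan-2-yl)phenol
Conditions: ethane-1,2-diol, p-TsOH·H2O (cat.), toluene, reflux (Dean–Stark); Et3N quench
Reagents that add atoms: ethane-1,2-diol, OCCO
Why: acid-catalysed acetalisation with azeotropic removal of water masks the formyl group, so that the arene holds neither an electrophile nor a para acceptor in the basic copper steps.

Step 6
Reactants: 6 (2S,3S)-2-[(benzyloxy)methyl]-3-[3,4-bis(benzyloxy)phenyl]oxirane; 8 2-bromo-4-(1,3-dioxolan-2-yl)phenol
Product: 10 cis ring C–D–E acetal (2R,3S)-3-[(benzyloxy)methyl]-2-[3,4-bis(benzyloxy)phenyl]-6-(1,3-dioxolan-2-yl)-2,3-dihydro-1,4-benzodioxine, via ring-opened bromo alcohol 9 (not isolated)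
Conditions: Cs2CO3 (2.5 equiv), DMF, 80 °C; then CuI (10 mol%), 1,10-phenanthroline (20 mol%), 110 °C, same pot
Reagents that add atoms: none
Why: The caesium phenoxide of 8 attacks the epoxide of 6 at the benzylic carbon C7' from the side opposite the oxirane oxygen (SN2), which makes the C7'–O4C bond with inversion and releases the C8' alkoxide (9 as its caesium salt), and monovalent copper bound by 1,10-phenanthroline then takes up this alkoxide, inserts into the neighbouring C–Br bond and forms the O3C–C3 bond by reductive elimination from trivalent copper. The closest known reaction type is the one-pot opening of epoxides by 2-halophenols followed by copper-catalysed intramolecular Ullmann-type O-arylation to 1,4-benzodioxanes. Ring D closes as a six-membered ring by C(aryl)–O bond formation from a seven-membered copper alkoxide–aryl chelate, the only closure open to the single free alkoxide. C7' is the one stereocentre made in the step, and its 7'R configuration follows from inversion of the 3S centre of the epoxide (substrate control), whereas C8' keeps the configuration set by the Sharpless epoxidation because its C–O bond is never broken, so that the trans epoxide should give the cis ring. The step needs attack at C7' and not at C8', inversion without ionisation, and no Smiles shift of ring C between O4C and O3C; the first is secured by benzylic activation of C7' together with the inductive deactivation of C8' by the C9' ether, the second by the absence of any Lewis or protic acid and by the benzyl cap on the para oxygen of ring E, and the third by the acetal, which leaves ring C without a para acceptor.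

Step 7
Reactants: 10 cis ring C–D–E acetal
Product: 11 (2R,3S)-3-[(benzyloxy)methyl]-2-[3,4-bis(benzyloxy)phenyl]-2,3-dihydro-1,4-benzodioxine-6-carbaldehyde
Conditions: PPTS (cat.), acetone–H2O (10:1), 40 °C
Reagents that add atoms: water, O
Why: acid-catalysed hydrolysis of the aryl dioxolane, made fast by the para oxygen O4C, should free the ring C aldehyde under conditions too mild to ionise the benzylic C7'–O bond or to touch the benzyl ethers.

Step 8
Reactants: 12 (R)-4-benzyl-1,3-oxazolidin-2-one; 13 bromoacetyl bromide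
Product: 14 (R)-4-benzyl-3-(bromoacetyl)-1,3-oxazolidin-2-one
Conditions: n-BuLi, THF, −78 °C; then BrCH2COBr, −78 → 0 °C
Reagents that add atoms: none
Why: N-acylation of the lithium salt of the oxazolidinone by the acyl bromide is much faster at −78 °C than SN2 at the CH2Br carbon and leaves the stereocentre of the auxiliary untouched.

Step 9
Reactants: 8 2-bromo-4-(1,3-dioxolan-2-yl)phenol; 14 (R)-4-benzyl-3-(bromoacetyl)-1,3-oxazolidin-2-one
Product: 15 (R)-4-benzyl-3-{[2-bromo-4-(1,3-dioxolan-2-yl)phenoxy]acetyl}-1,3-oxazolidin-2-one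
Conditions: K2CO3, acetone, rt
Reagents that add atoms: none
Why: Williamson O-alkylation, in which the potassium phenoxide displaces the activated α-bromide of the imide by SN2 far faster than it attacks either carbonyl group, which puts the O4A–C8 bond in place before C8 becomes stereogenic.

Step 10
Reactants: 15 (R)-4-benzyl-3-{[2-bromo-4-(1,3-dioxolan-2-yl)phenoxy]acetyl}-1,3-oxazolidin-2-one; 11 ring C–D–E aldehyde
Product: 17 syn-aldol adduct (4R)-4-benzyl-3-[(2R,3S)-2-[2-bromo-4-(1,3-dioxolan-2-yl)phenoxy]-3-hydroxy-3-{ring C–D–E aryl group of 11}propanoyl]-1,3-oxazolidin-2-one, via Z dibutylboron enolate 16 (not isolated)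
Conditions: Bu2BOTf, iPr2NEt, CH2Cl2, −78 → 0 °C; then 11, −78 → 0 °C; pH 7 buffer, MeOH, 30% H2O2, 0 °C
Reagents that add atoms: none
Why: Evans syn-aldol addition, in which the Z boron enolate reacts through a closed chair (Zimmerman–Traxler) transition state on the enolate face left open by the benzyl group of the (R)-auxiliary, which sets C7 (S) and C8 in the syn relation and in the absolute sense that becomes 7S,8S once C9 is CH2O, the distant stereocentres of ring D having no influence.

Step 11
Reactants: 17 syn-aldol adduct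
Product: 18 (1S,2S)-2-[2-bromo-4-(1,3-dioxolan-2-yl)phenoxy]-1-{ring C–D–E aryl group of 11}propane-1,3-diol
Conditions: LiBH4, H2O (1 equiv), THF, 0 °C
Reagents that add atoms: none
Why: reductive cleavage of the imide by the borohydride (hydride addition to the exocyclic carbonyl activated by lithium chelation) turns C9 into CH2OH and returns the auxiliary without touching C7, C8, the aryl bromide or the acetals.

Step 12
Reactants: 18 (1S,2S)-1,3-diol
Product: 19 (1S,2S)-2-[2-bromo-4-(1,3-dioxolan-2-yl)phenoxy]-3-[(tert-butyldiphenylsilyl)oxy]-1-{ring C–D–E aryl group of 11}propan-1-ol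
Conditions: TBDPSCl, imidazole, CH2Cl2, 0 °C
Reagents that add atoms: tert-butyl(chloro)diphenylsilane, CC(C)(C)[Si](Cl)(c1ccccc1)c1ccccc1
Why: silylation of the primary C9 hydroxyl by the bulky chlorosilane is much faster than that of the hindered benzylic C7 hydroxyl, and this silyl group is chosen because it should not migrate to O7 under the basic conditions of the next step.

Step 13
Reactants: 19 (1S,2S)-bromo alcohol silyl ether
Product: 20 2-[(2S,3S)-3-{(2R,3S)-3-[(benzyloxy)methyl]-2-[3,4-bis(benzyloxy)phenyl]-2,3-dihydro-1,4-benzodioxin-6-yl}-2-{[(tert-butyldiphenylsilyl)oxy]methyl}-2,3-dihydro-1,4-benzodioxin-6-yl]-1,3-dioxolane (rings A to E)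
Conditions: CuI (20 mol%), 3,4,7,8-tetramethyl-1,10-phenanthroline (40 mol%), Cs2CO3, toluene, 110 °C
Reagents that add atoms: none
Why: intramolecular Ullmann-type O-arylation, in which the C7 alkoxide is arylated at the ring A bromide through a copper alkoxide without the C7–O bond ever being broken, so that the syn relation from the aldol becomes the trans ring B (7S,8S), while the acetal keeps ring A free of a para acceptor and so excludes a Smiles exchange of O7 and O8.

Step 14
Reactants: 20 pentacyclic tribenzyl ether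
Product: 21 pentacyclic triol with free ring E catechol and free C9' hydroxyl (acetal and silyl ether retained)
Conditions: H2 (1 atm), Pd(OH)2 on carbon, NaHCO3 (solid), EtOAc–EtOH, rt
Reagents that add atoms: none
Why: hydrogenolysis of the three benzyl ethers is placed here because the molecule holds no alkene and no aryl bromide at this point, the silyl ether is inert, and the neutral buffered medium should spare the acetal and the secondary benzylic C7–O and C7'–O bonds of the two dioxane rings.

Step 15
Reactants: 21 pentacyclic triol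
Product: 22 tris(tert-butyldimethylsilyl) ether of 21 (both ring E oxygens and O9')
Conditions: TBSCl, imidazole, DMF, rt
Reagents that add atoms: tert-butyl(chloro)dimethylsilane, CC(C)(C)[Si](C)(C)Cl
Why: imidazole-promoted silylation covers the two phenols and the primary alcohol with groups that survive the remaining neutral steps and can be removed by fluoride at the end.

Step 16
Reactants: 22 persilylated acetal
Product: 23 persilylated ring A aldehyde (6-carbaldehyde of the ring A/B benzodioxine)
Conditions: PPTS (cat.), acetone–H2O (20:1), rt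
Reagents that add atoms: water, O
Why: acid-catalysed hydrolysis of the electron-rich aryl dioxolane is fast under pyridinium tosylate catalysis, which aryl and primary alkyl silyl ethers and the protected cis ring D should tolerate.

Step 17
Reactants: 23 persilylated ring A aldehyde; 24 (triphenylphosphoranylidene)acetaldehyde
Product: 25 persilylated (E)-enal
Conditions: toluene, 80 °C
Reagents that add atoms: none
Why: Wittig olefination by the stabilised formyl ylide should give the E enal directly under neutral conditions that keep the aryl silyl ethers.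

Step 18
Reactants: 25 persilylated (E)-enal
Product: 26 CNP0302404.1, (E)-3-[(2S,3S)-3-[(2R,3S)-2-(3,4-dihydroxyphenyl)-3-(hydroxymethyl)-2,3-dihydro-1,4-benzodioxin-6-yl]-2-(hydroxymethyl)-2,3-dihydro-1,4-benzodioxin-6-yl]prop-2-enal
Conditions: HF·pyridine, pyridine, THF, 0 °C → rt; Me3SiOMe quench
Reagents that add atoms: none
Why: fluoride-mediated cleavage of all four Si–O bonds in a buffered, slightly acidic medium frees the catechol without forming its phenoxide, so that the cis ring D should not epimerise at C7' through a quinone methide and the enal is not attacked.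

**Compound list**

1 | 3,4-bis(benzyloxy)benzaldehyde | O=Cc1ccc(OCc2ccccc2)c(OCc2ccccc2)c1 | starting material
2 | triethyl phosphonoacetate | CCOC(=O)CP(=O)(OCC)OCC | starting material
3 | ethyl (E)-3-[3,4-bis(benzyloxy)phenyl]prop-2-enoate | CCOC(=O)/C=C/c1ccc(OCc2ccccc2)c(OCc2ccccc2)c1 | intermediate
4 | (E)-3-[3,4-bis(benzyloxy)phenyl]prop-2-en-1-ol | OC/C=C/c1ccc(OCc2ccccc2)c(OCc2ccccc2)c1 | intermediate
5 | [(2S,3S)-3-[3,4-bis(benzyloxy)phenyl]oxiran-2-yl]methanol | OC[C@@H]1O[C@H]1c1ccc(OCc2ccccc2)c(OCc2ccccc2)c1 | intermediate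
6 | (2S,3S)-2-[(benzyloxy)methyl]-3-[3,4-bis(benzyloxy)phenyl]oxirane | c1ccccc1COC[C@@H]1O[C@H]1c1ccc(OCc2ccccc2)c(OCc2ccccc2)c1 | intermediate
7 | 3-bromo-4-hydroxybenzaldehyde | O=Cc1ccc(O)c(Br)c1 | starting material
8 | 2-bromo-4-(1,3-dioxolan-2-yl)phenol | Oc1ccc(C2OCCO2)cc1Br | intermediate
9 | (2S,3R)-1-(benzyloxy)-3-[3,4-bis(benzyloxy)phenyl]-3-[2-bromo-4-(1,3-dioxolan-2-yl)phenoxy]propan-2-ol (not isolated) | O[C@@H](COCc1ccccc1)[C@@H](c1ccc(OCc2ccccc2)c(OCc2ccccc2)c1)Oc1ccc(C2OCCO2)cc1Br | intermediate
10 | (2R,3S)-3-[(benzyloxy)methyl]-2-[3,4-bis(benzyloxy)phenyl]-6-(1,3-dioxolan-2-yl)-2,3-dihydro-1,4-benzodioxine (cis) | C1COC(O1)c1ccc2c(c1)O[C@@H](COCc1ccccc1)[C@@H](c1ccc(OCc3ccccc3)c(OCc3ccccc3)c1)O2 | intermediate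
11 | (2R,3S)-3-[(benzyloxy)methyl]-2-[3,4-bis(benzyloxy)phenyl]-2,3-dihydro-1,4-benzodioxine-6-carbaldehyde | O=Cc1ccc2c(c1)O[C@@H](COCc1ccccc1)[C@@H](c1ccc(OCc3ccccc3)c(OCc3ccccc3)c1)O2 | intermediate
12 | (R)-4-benzyl-1,3-oxazolidin-2-one | O=C1N[C@H](Cc2ccccc2)CO1 | starting material
13 | bromoacetyl bromide | BrCC(Br)=O | starting material
14 | (R)-4-benzyl-3-(bromoacetyl)-1,3-oxazolidin-2-one | O=C(CBr)N1[C@H](Cc2ccccc2)COC1=O | intermediate
15 | (R)-4-benzyl-3-{[2-bromo-4-(1,3-dioxolan-2-yl)phenoxy]acetyl}-1,3-oxazolidin-2-one | O=C(COc1ccc(C2OCCO2)cc1Br)N1[C@H](Cc2ccccc2)COC1=O | intermediate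
16 | Z dibutylboron enolate of 15 (not isolated) | CCCCB(CCCC)O/C(N1[C@H](Cc2ccccc2)COC1=O)=C\Oc1ccc(C2OCCO2)cc1Br | intermediate
17 | (4R)-4-benzyl-3-[(2R,3S)-3-{(2R,3S)-3-[(benzyloxy)methyl]-2-[3,4-bis(benzyloxy)phenyl]-2,3-dihydro-1,4-benzodioxin-6-yl}-2-[2-bromo-4-(1,3-dioxolan-2-yl)phenoxy]-3-hydroxypropanoyl]-1,3-oxazolidin-2-one | O[C@@H](c1ccc2c(c1)O[C@@H](COCc1ccccc1)[C@@H](c1ccc(OCc3ccccc3)c(OCc3ccccc3)c1)O2)[C@H](C(=O)N1[C@H](Cc2ccccc2)COC1=O)Oc1ccc(C2OCCO2)cc1Br | intermediate
18 | (1S,2S)-1-{(2R,3S)-3-[(benzyloxy)methyl]-2-[3,4-bis(benzyloxy)phenyl]-2,3-dihydro-1,4-benzodioxin-6-yl}-2-[2-bromo-4-(1,3-dioxolan-2-yl)phenoxy]propane-1,3-diol | O[C@@H](c1ccc2c(c1)O[C@@H](COCc1ccccc1)[C@@H](c1ccc(OCc3ccccc3)c(OCc3ccccc3)c1)O2)[C@H](CO)Oc1ccc(C2OCCO2)cc1Br | intermediate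
19 | (1S,2S)-1-{(2R,3S)-3-[(benzyloxy)methyl]-2-[3,4-bis(benzyloxy)phenyl]-2,3-dihydro-1,4-benzodioxin-6-yl}-2-[2-bromo-4-(1,3-dioxolan-2-yl)phenoxy]-3-[(tert-butyldiphenylsilyl)oxy]propan-1-ol | O[C@@H](c1ccc2c(c1)O[C@@H](COCc1ccccc1)[C@@H](c1ccc(OCc3ccccc3)c(OCc3ccccc3)c1)O2)[C@H](CO[Si](c1ccccc1)(c1ccccc1)C(C)(C)C)Oc1ccc(C2OCCO2)cc1Br | intermediate
20 | 2-[(2S,3S)-3-{(2R,3S)-3-[(benzyloxy)methyl]-2-[3,4-bis(benzyloxy)phenyl]-2,3-dihydro-1,4-benzodioxin-6-yl}-2-{[(tert-butyldiphenylsilyl)oxy]methyl}-2,3-dihydro-1,4-benzodioxin-6-yl]-1,3-dioxolane | C1COC(O1)c1ccc2c(c1)O[C@@H](c1ccc3c(c1)O[C@@H](COCc1ccccc1)[C@@H](c1ccc(OCc4ccccc4)c(OCc4ccccc4)c1)O3)[C@H](CO[Si](c1ccccc1)(c1ccccc1)C(C)(C)C)O2 | intermediate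
21 | 4-[(2R,3S)-6-[(2S,3S)-2-{[(tert-butyldiphenylsilyl)oxy]methyl}-6-(1,3-dioxolan-2-yl)-2,3-dihydro-1,4-benzodioxin-3-yl]-3-(hydroxymethyl)-2,3-dihydro-1,4-benzodioxin-2-yl]benzene-1,2-diol | C1COC(O1)c1ccc2c(c1)O[C@@H](c1ccc3c(c1)O[C@@H](CO)[C@@H](c1ccc(O)c(O)c1)O3)[C@H](CO[Si](c1ccccc1)(c1ccccc1)C(C)(C)C)O2 | intermediate
22 | tris(tert-butyldimethylsilyl) ether of 21 at both ring E oxygens and O9' | C1COC(O1)c1ccc2c(c1)O[C@@H](c1ccc3c(c1)O[C@@H](CO[Si](C)(C)C(C)(C)C)[C@@H](c1ccc(O[Si](C)(C)C(C)(C)C)c(O[Si](C)(C)C(C)(C)C)c1)O3)[C@H](CO[Si](c1ccccc1)(c1ccccc1)C(C)(C)C)O2 | intermediate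
23 | (2S,3S)-3-{(2R,3S)-2-[3,4-bis(tert-butyldimethylsilyloxy)phenyl]-3-[(tert-butyldimethylsilyloxy)methyl]-2,3-dihydro-1,4-benzodioxin-6-yl}-2-{[(tert-butyldiphenylsilyl)oxy]methyl}-2,3-dihydro-1,4-benzodioxine-6-carbaldehyde | O=Cc1ccc2c(c1)O[C@@H](c1ccc3c(c1)O[C@@H](CO[Si](C)(C)C(C)(C)C)[C@@H](c1ccc(O[Si](C)(C)C(C)(C)C)c(O[Si](C)(C)C(C)(C)C)c1)O3)[C@H](CO[Si](c1ccccc1)(c1ccccc1)C(C)(C)C)O2 | intermediate
24 | (triphenylphosphoranylidene)acetaldehyde | O=CC=P(c1ccccc1)(c1ccccc1)c1ccccc1 | starting material
25 | (E)-3-[(2S,3S)-3-{(2R,3S)-2-[3,4-bis(tert-butyldimethylsilyloxy)phenyl]-3-[(tert-butyldimethylsilyloxy)methyl]-2,3-dihydro-1,4-benzodioxin-6-yl}-2-{[(tert-butyldiphenylsilyl)oxy]methyl}-2,3-dihydro-1,4-benzodioxin-6-yl]prop-2-enal | O=C/C=C/c1ccc2c(c1)O[C@@H](c1ccc3c(c1)O[C@@H](CO[Si](C)(C)C(C)(C)C)[C@@H](c1ccc(O[Si](C)(C)C(C)(C)C)c(O[Si](C)(C)C(C)(C)C)c1)O3)[C@H](CO[Si](c1ccccc1)(c1ccccc1)C(C)(C)C)O2 | intermediate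
26 | CNP0302404.1, (E)-3-[(2S,3S)-3-[(2R,3S)-2-(3,4-dihydroxyphenyl)-3-(hydroxymethyl)-2,3-dihydro-1,4-benzodioxin-6-yl]-2-(hydroxymethyl)-2,3-dihydro-1,4-benzodioxin-6-yl]prop-2-enal | O=C/C=C/c1ccc2c(c1)O[C@@H](c1ccc3c(c1)O[C@@H](CO)[C@@H](c1ccc(O)c(O)c1)O3)[C@H](CO)O2 | target

**Step count and risks**

Total: 18 steps. Longest linear sequence: 15 steps from 1 (steps 1, 2, 3, 4, 6, 7, 10, 11, 12, 13, 14, 15, 16, 17, 18).

Steps most likely to fail:

Step 6 (key step). The phenoxide may attack C8' in competition with C7'. The domino may also stall after the opening, because the hindered secondary caesium alkoxide is arylated slowly at an electron-rich, ortho-oxygenated aryl bromide and hydrodebromination can take over in hot DMF. The fallback sets out from 6 and 8 and separates the two events. The opening is run with Cs2CO3 alone (DMF, 80 °C) and bromo alcohol 9 is isolated and freed from any regioisomer. Ring D is then closed in a separate palladium-catalysed etherification (Pd(OAc)2, racemic 2-(di-tert-butylphosphino)-1,1'-binaphthyl, Cs2CO3, toluene, 80 °C). This closure runs through oxidative addition of zerovalent palladium to the C–Br bond and C–O reductive elimination from divalent palladium, not through a copper alkoxide, and again leaves the C8'–O bond intact. It comes back to the route at 10 and makes no compound outside the list (F0).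

Step 3. The p-alkoxybenzylic epoxide may be opened by tartrate, isopropanol or tert-butanol on the Lewis-acidic titanium centre during the reaction or the work-up, so that material is lost before it can be benzylated. The fallback sets out from 4 and avoids both titanium and the free epoxy alcohol. O-Benzylation (NaH, BnBr, THF, 0 °C) should give 1,2-bis(benzyloxy)-4-[(E)-3-(benzyloxy)prop-1-enyl]benzene F1. A Shi epoxidation follows, with the enantiomer of the fructose-derived ketone (prepared from L-sorbose), KHSO5 (as 2KHSO5·KHSO4·K2SO4), K2CO3 and Bu4NHSO4 in MeCN–dimethoxymethane–aqueous Na2B4O7 buffer at 0 °C. The chiral dioxirane should transfer oxygen to the trans alkene through a spiro transition state. The fructose-derived ketone gives the (R,R) series with trans-β-substituted styrenes, so its enantiomer is needed for the (2S,3S) epoxide, and the basic medium protects the epoxide. The fallback comes back to the route at 6, and 5 is bypassed.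

Step 17. The product enal is more electrophilic than the electron-rich ring A aldehyde, so a second olefination to the dienal may compete while conversion of 23 is still incomplete. The fallback sets out from 23 and builds the enal in three redox-controlled operations. Wittig olefination with Ph3P=CHCO2Et (toluene, 80 °C) should give ethyl (E)-cinnamate F2, which cannot react further with the ylide. Reduction with iBu2AlH (CH2Cl2, −78 °C) should give the (E)-allylic alcohol F3, the other hydroxyls being silylated. Oxidation of this single allylic alcohol with MnO2 (CH2Cl2, rt) comes back to the route at 25.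

Further compounds
F0 | step 6 | none | none
F1 | step 3 | 1,2-bis(benzyloxy)-4-[(E)-3-(benzyloxy)prop-1-enyl]benzene | c1ccccc1COC/C=C/c1ccc(OCc2ccccc2)c(OCc2ccccc2)c1
F2 | step 17 | ethyl (E)-3-[(2S,3S)-3-{(2R,3S)-2-[3,4-bis(tert-butyldimethylsilyloxy)phenyl]-3-[(tert-butyldimethylsilyloxy)methyl]-2,3-dihydro-1,4-benzodioxin-6-yl}-2-{[(tert-butyldiphenylsilyl)oxy]methyl}-2,3-dihydro-1,4-benzodioxin-6-yl]prop-2-enoate | CCOC(=O)/C=C/c1ccc2c(c1)O[C@@H](c1ccc3c(c1)O[C@@H](CO[Si](C)(C)C(C)(C)C)[C@@H](c1ccc(O[Si](C)(C)C(C)(C)C)c(O[Si](C)(C)C(C)(C)C)c1)O3)[C@H](CO[Si](c1ccccc1)(c1ccccc1)C(C)(C)C)O2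
F3 | step 17 | (E)-3-[(2S,3S)-3-{(2R,3S)-2-[3,4-bis(tert-butyldimethylsilyloxy)phenyl]-3-[(tert-butyldimethylsilyloxy)methyl]-2,3-dihydro-1,4-benzodioxin-6-yl}-2-{[(tert-butyldiphenylsilyl)oxy]methyl}-2,3-dihydro-1,4-benzodioxin-6-yl]prop-2-en-1-ol | OC/C=C/c1ccc2c(c1)O[C@@H](c1ccc3c(c1)O[C@@H](CO[Si](C)(C)C(C)(C)C)[C@@H](c1ccc(O[Si](C)(C)C(C)(C)C)c(O[Si](C)(C)C(C)(C)C)c1)O3)[C@H](CO[Si](c1ccccc1)(c1ccccc1)C(C)(C)C)O2
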